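## The problem

Catechin 7,3'-di-O-gallate (26) is a 2,3-trans-flavan-3-ol: a dihydropyran ring C fused to the phloroglucinol-type ring A, with the catechol ring B on C2, a hydroxyl on C3, and C2 (R) and C3 (S) as the only stereocentres. Five oxygens must be told apart, since O7 and O3' carry galloyl esters while O5, O4' and O3 stay free; the pair O3'/O4' on one catechol is the hardest to differentiate. C3 is the anchor for stereocontrol: it can be set in an acyclic precursor and then direct C2, whereas C3 itself is lost whenever a carbonyl or oxocarbenium carbon at C2 is allowed to enolise. Both esters are aryl esters that do not tolerate strong base, excess hydride or nucleophilic amines, and the 3'-gallate can migrate to O4' as soon as that phenol is free in a basic medium. Ring A is a very electron-rich arene that reacts with acids, electrophiles and oxidants at carbon, and the free polyphenol is oxidised above neutral pH, so the last operations must be neutral or slightly acidic. The feature that opens a less obvious construction is the 1,3,4-pattern of ring B: C1' bears C2 of the flavan, C3' (meta) the gallate oxygen and C4' (para) the free hydroxyl. This is the orientation in which a buta-1,3-diene with a silyloxy group on one inner carbon and an aroyloxy group on the other adds to an acyl-substituted alkyne, so ring B can be made by forming C1'–C2' and C5'–C6' with the gallate already on O3'.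

## Retrosynthesis

**Unmasking (26 from 25 from 24).** The last cuts are the eight benzyl C–O bonds of 25 and, one step earlier, the Si–O bond at O4' of 24. Every oxygen that ends as a free hydroxyl, except O4', is benzylated, so one neutral hydrogenolysis gives 26; the aryl esters exclude basic or nucleophilic deprotection. O4' carries a silyl group because the diene of the key step needs it. It is removed under acidic fluoride so that the catechol monoester never meets a phenoxide-forming base. Compound 24 differs from 26 only in protecting groups.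

**The 7-gallate (24 from 23 and 15).** The ester C–O bond at O7 is cut. Carrying this ester from the start is not possible, because it would not survive the enolate and organomagnesium steps that build the chain. The forward acylation asks that O7 be the only free hydroxyl of 23. This fixes benzyl on O5 and O3 and puts on O7 a group that leaves together with the one on O1.

**Ring C (23 from 22).** The O1–C2 bond is cut. Two neighbouring closures were weighed and set aside:
- Reductive closure of ketone 20 through its cyclic hemiketal passes an oxocarbenium ion. Hydride should add anti to the pseudoaxial C3 oxygen and give the 2,3-cis series, and loss of H3 to a flav-2-ene would erode C3.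
- Ionisation at C2 with capture by the phenol is poorly matched to this ring B, whose cation is destabilised by the meta aroyloxy group and the neighbouring alkoxy carbon.

The same features make an SN2 closure clean. An intramolecular Mitsunobu etherification of the (1S,2S)-alcohol 22 inverts C2 and gives the 2,3-trans flavan. Compound 22 is acyclic, and it must have O1 free and the benzylic alcohol syn to the C3 benzyloxy group.

**Setting C2 (22 from 21 from 20).** The two acetal C–O bonds on O1 and O7 and then the C2–H bond are cut. The carbonyl is reduced before O1 is freed, so a free ortho phenol never meets the ketone under acid. The reduction of 20 must follow the Felkin–Anh course, which calls for a bulky, non-chelating hydride; C3 then controls C2. Ketone 20 has one stereocentre.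

**Ring B (20 from 19; 19 from 13 and 18).** Aromatic ring B is taken back to cyclohexa-1,4-diene 19, one dehydrogenation away, and 19 is cut at C1'–C2' and C5'–C6' into ynone 13 and diene 18. Against buying a catechol and differentiating its oxygens by selective protection, this cut lets the orbital bias of the cycloaddition place the gallate on O3' and the silyl ether on O4'. The gallate enters only after all strongly basic steps. The precursors are far simpler: 13 holds ring A, C4, C3 and C2, and 18 is a four-carbon unit. The forward reaction must be regioselective (acyl para to silyloxy) and must run under neutral conditions so that the C3–H next to the carbonyl is not touched.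

**The diene (18 from 17; 17 from 16 and 15; 15 from 14).** The Si–O bond of 18 is cut to enol ester 17, and the enol ester C–O bond of 17 to biacetyl 16 and acid chloride 15, made from acid 14. The diketone supplies all four diene carbons with both oxygens in place. The forward steps ask for O-acylation of one enolate and silylation of the other.

**The ynone (13 from 12 from 11; 11 from 9 and 5; 9 from 6 and 7).** The alkyne–carbonyl bond is cut to Weinreb amide 12, the amide to imide 11, and the C3–C4 bond of 11 to glycolate imide 9 and benzylic bromide 5. An auxiliary-controlled glycolate alkylation sets C3 with its oxygen already benzylated, which is shorter than routes through a diol. Imide 9 comes from oxazolidinone 6 and acid chloride 7.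

**Ring A (5 from 4 from 3 from 2 from 1).** The C–Br bond, the benzylic C–O bond and three ether bonds are cut back to 2,4,6-trihydroxybenzaldehyde 1. The formyl group differentiates the phenols: two are acetalised first (O7 and the future O1), and the chelated one is benzylated afterwards (O5). The two acetals later leave together under mild acid, which spares benzyl ethers, the aryl silyl ether and the aryl ester.

## Roads not taken

**Alternative 1:** The cut is the O1–C2 bond of ring C in a flavan that still lacks both gallates, 5,4'-di-O-benzylcatechin A1. In the forward key step, acid in methanol removes three methoxymethyl groups from the 1,3-diarylpropane-1,2-diol A2 (a mixture of C1 epimers), ionises its benzylic hydroxyl, and the freed ortho phenol of ring A captures the cation.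
- Merits: ring B is bought as an arene; the benzylic carbon of A2 needs no control because both epimers converge; A1 exposes exactly the two phenols (O7 and O3') that are to be galloylated, so both esters go on in one step.
- Weak points for this target: the 2,3-trans outcome is a preference of the cation closure, not a stereospecific event. The ionisation works only because ring B of A2 carries two donor oxygens, so the gallate cannot be present earlier. The double galloylation must distinguish two phenols from the free secondary 3-OH of A1. The O3'/O4' distinction rests on selective alkylation of a catechol aldehyde.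
- Comparison: this road is shorter and uses routine steps; on step economy it is the better one. The chosen plan sets against it a stereospecific closure at C2, an O3 that stays benzylated to the end so that no acylation needs chemoselectivity, and an O3'/O4' differentiation that comes with the bond construction.

**Alternative 2:** The cut removes O1–C2 and C3–C4 together and leads to the fully protected flavan A3. In the forward key step, a chiral phosphoric acid dehydrates the ring A salicyl alcohol A4, which already carries the 7-gallate, to an ortho-quinone methide. This adds the (E)-enol carbonate A5 of ring B in a hetero-Diels–Alder reaction.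
- Merits: it is the most convergent road. Ring C, both stereocentres and both gallates are in place after one step; the E geometry of A5 translates into the trans relationship; A3 carries only hydrogenolysable groups, so a single step would finish the synthesis.
- Weak points: one step must deliver regio-, diastereo- and enantiocontrol together. An enol carbonate is a weak 2π donor, and its aryl group (with a meta acyloxy substituent) and its carbonate oxygen polarise the alkene in opposite senses, so bonding of O1 to the aryl-bearing carbon is not assured. Enantioselective acid catalysis with such an acyclic enol ester would be a new method. A5 must be made geometrically pure, A4 holds an aryl ester on a ring that ionises readily, and the O3'/O4' pair is again differentiated by classical protection.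
- Comparison: if its key step worked, this road would be clearly shorter. The chosen plan sets against it that every step is a known reaction type and that the two stereocentres are set in separate, well-understood events.

**Alternative 3:** The cut is C4–C4a and O1–C2 with ring A at the oxidation level of a cyclohexane-1,3-dione, giving hexahydrochromenone A6 (both C7 epimers). In the forward key step, an amino acid catalyst condenses the 5-silyloxy dione A7 with the trans-epoxy aldehyde A8, a dihydropyridine hydride donor reduces the alkylidene dione, and the enol oxygen opens the epoxide at its benzylic carbon with inversion.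
- Merits: O5 and O7 are differentiated by oxidation level. The electron-rich ring A and its labile benzylic electrophile are avoided, which is a real advantage over steps 4 and 6 of the chosen route. C3 comes from the epoxide and C2 from a stereospecific opening; a trans epoxide gives the trans flavan.
- Weak points: ring A must later be dehydrogenated next to the benzylic ether at C2 and the free 3-OH, and β-elimination of the C7 silyloxy group from the β-silyloxy ketone competes and would delete O7. The epoxide must open in the 6-endo mode and the epoxy aldehyde must survive an amine catalyst. The ring B oxygens of A8 are differentiated by selective protection, and the 3'-gallate would be installed late on a catechol mono-ether, where acyl migration threatens.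
- Comparison: both roads defer an aromatisation, and the step counts should be similar. This road handles ring A better. The chosen plan handles ring B better, because cyclohexadiene 19 is one dehydrogenation from the arene with no leaving group to lose and the gallate never has to be placed on a free catechol.

Key step: step 12

Assumption: compounds 1, 6, 7, 14 and 16 are bought; cycloadduct 19 is used without purification, and a minor regioisomer from step 12, if formed, is removed at ketone 20.

## Route

Step 1
Reactants: 1 2,4,6-trihydroxybenzaldehyde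
Product: 2 2-hydroxy-4,6-bis(methoxymethoxy)benzaldehyde
Conditions: MOMCl (2.1 equiv), i-Pr2NEt, CH2Cl2, 0 °C to rt
Reagents that add atoms: chloromethyl methyl ether, COCCl
Why: O-Alkylation with a hard chloromethyl ether under amine base takes the 4-OH and one 2-OH, while the remaining ortho-OH is held in a hydrogen bond to the formyl group and stays free; the formyl group also damps C-alkylation of the ring.

Step 2
Reactants: 2 2-hydroxy-4,6-bis(methoxymethoxy)benzaldehyde
Product: 3 2-(benzyloxy)-4,6-bis(methoxymethoxy)benzaldehyde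
Conditions: BnBr, K2CO3, DMF, rt
Reagents that add atoms: benzyl bromide, BrCc1ccccc1
Why: Williamson etherification of the chelated phenol; it fixes benzyl on the oxygen that becomes O5 and leaves acetals on the oxygens that become O1 and O7.

Step 3
Reactants: 3 2-(benzyloxy)-4,6-bis(methoxymethoxy)benzaldehyde
Product: 4 [2-(benzyloxy)-4,6-bis(methoxymethoxy)phenyl]methanol
Conditions: NaBH4, MeOH–THF, 0 °C
Reagents that add atoms: none
Why: Borohydride reduction of an aryl aldehyde; acetals and the benzyl ether are inert.

Step 4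
Reactants: 4 [2-(benzyloxy)-4,6-bis(methoxymethoxy)phenyl]methanol
Product: 5 1-(benzyloxy)-2-(bromomethyl)-3,5-bis(methoxymethoxy)benzene
Conditions: CBr4, PPh3, 2,6-lutidine, CH2Cl2, −20 to 0 °C; used crude at once
Reagents that add atoms: carbon tetrabromide, BrC(Br)(Br)Br
Why: Appel bromination under neutral, buffered conditions avoids the acid that would cleave the acetals; the trialkoxybenzyl bromide ionises easily, so it is not chromatographed and goes into step 6 the same day.

Step 5
Reactants: 6 (R)-4-benzyloxazolidin-2-one, 7 benzyloxyacetyl chloride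
Product: 9 (R)-4-benzyl-3-[2-(benzyloxy)acetyl]oxazolidin-2-one, via lithium oxazolidinide 8 (not isolated)
Conditions: n-BuLi, THF, −78 °C; then 7, −78 to 0 °C
Reagents that add atoms: none
Why: N-Acylation of the lithiated oxazolidinone with an acid chloride, the standard entry to Evans glycolate imides.

Step 6
Reactants: 9 (R)-4-benzyl-3-[2-(benzyloxy)acetyl]oxazolidin-2-one, 5 1-(benzyloxy)-2-(bromomethyl)-3,5-bis(methoxymethoxy)benzene
Product: 11 (R)-4-benzyl-3-{(S)-2-(benzyloxy)-3-[2-(benzyloxy)-4,6-bis(methoxymethoxy)phenyl]propanoyl}oxazolidin-2-one, via sodium enolate 10 (not isolated)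
Conditions: 9 (1.5 equiv), NaN(SiMe3)2, THF, −78 °C; then 5, −78 to −45 °C
Reagents that add atoms: none
Why: Evans glycolate alkylation: the sodium-chelated (Z)-enolate is attacked by the reactive benzylic bromide on the face opposite the benzyl group of the auxiliary, which with the (R)-auxiliary sets the (S)-configuration of the carbon that becomes C3; the enolate is kept below −40 °C and used in excess.

Step 7
Reactants: 11 (R)-4-benzyl-3-{(S)-2-(benzyloxy)-3-[2-(benzyloxy)-4,6-bis(methoxymethoxy)phenyl]propanoyl}oxazolidin-2-one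
Product: 12 (S)-2-(benzyloxy)-3-[2-(benzyloxy)-4,6-bis(methoxymethoxy)phenyl]-N-methoxy-N-methylpropanamide
Conditions: MeNHOMe·HCl, AlMe3, CH2Cl2, −20 to 0 °C; aq. KNaC4H4O6 work-up
Reagents that add atoms: N,O-dimethylhydroxylamine hydrochloride, CNOC.Cl
Why: Transamination of the N-acyl oxazolidinone with the aluminium amide MeAl(Cl)N(OMe)Me (Weinreb amide formation) cleaves the exocyclic acyl–N bond without touching the α-stereocentre; auxiliary 6 is recovered.

Step 8
Reactants: 12 (S)-2-(benzyloxy)-3-[2-(benzyloxy)-4,6-bis(methoxymethoxy)phenyl]-N-methoxy-N-methylpropanamide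
Product: 13 (S)-4-(benzyloxy)-5-[2-(benzyloxy)-4,6-bis(methoxymethoxy)phenyl]pent-1-yn-3-one
Conditions: HC≡CMgBr, THF, −78 to 0 °C; cold aq. NaHSO4 quench
Reagents that add atoms: ethynylmagnesium bromide, C#C[Mg]Br
Why: Weinreb ketone synthesis: the alkynylmagnesium reagent adds once and the chelated tetrahedral adduct collapses only on quench; the cold acidic quench keeps the liberated hydroxylamine from adding to the ynone, and the α-alkoxy stereocentre is not enolised at low temperature.

Step 9
Reactants: 14 3,4,5-tris(benzyloxy)benzoic acid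
Product: 15 3,4,5-tris(benzyloxy)benzoyl chloride
Conditions: (COCl)2, DMF (cat.), CH2Cl2, 0 °C to rt; evaporated
Reagents that add atoms: oxalyl chloride, O=C(Cl)C(=O)Cl
Why: Acid chloride formation with catalytic formamide activation; benzyl ethers are inert.

Step 10
Reactants: 16 biacetyl (butane-2,3-dione), 15 3,4,5-tris(benzyloxy)benzoyl chloride
Product: 17 3-oxobut-1-en-2-yl 3,4,5-tris(benzyloxy)benzoate
Conditions: 16 (excess), Et3N, DMPU, THF, 0 °C to rt
Reagents that add atoms: none
Why: O-Acylation of the amine-generated enolate of the 1,2-diketone in a dipolar medium gives the 1-acetylvinyl ester, a known route to captodative enol esters; the excess of volatile diketone favours acylation over its self-condensation.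

Step 11
Reactants: 17 3-oxobut-1-en-2-yl 3,4,5-tris(benzyloxy)benzoate
Product: 18 3-(triisopropylsilyloxy)buta-1,3-dien-2-yl 3,4,5-tris(benzyloxy)benzoate
Conditions: TIPSOTf, Et3N, CH2Cl2, 0 °C
Reagents that add atoms: triisopropylsilyl trifluoromethanesulfonate, CC(C)[Si](C(C)C)(C(C)C)OS(=O)(=O)C(F)(F)F
Why: Soft enolisation of the methyl ketone with a silyl triflate and amine gives the silyl enol ether, that is the 2-aroyloxy-3-silyloxydiene; triisopropylsilyl is chosen because the aryl silyl ether derived from it withstands the acid of step 15.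

Step 12
Reactants: 13 (S)-4-(benzyloxy)-5-[2-(benzyloxy)-4,6-bis(methoxymethoxy)phenyl]pent-1-yn-3-one, 18 3-(triisopropylsilyloxy)buta-1,3-dien-2-yl 3,4,5-tris(benzyloxy)benzoate
Product: 19 5-{(S)-2-(benzyloxy)-3-[2-(benzyloxy)-4,6-bis(methoxymethoxy)phenyl]propanoyl}-2-(triisopropylsilyloxy)cyclohexa-1,4-dien-1-yl 3,4,5-tris(benzyloxy)benzoate
Conditions: 18 (1.5 equiv), BHT (cat.), toluene, 100 °C, sealed tube
Reagents that add atoms: none
Why: The step is a concerted but asynchronous [4+2] cycloaddition of normal electron demand between the diene HOMO and the LUMO of the alkynyl ketone. The silyloxy group is the stronger donor, so the largest HOMO coefficient lies on the CH2 next to the silyloxy carbon; this terminus bonds to the β-carbon of the ynone and the CH2 next to the aroyloxy carbon bonds to the acyl-bearing carbon. The closest known reaction type is the thermal Diels–Alder reaction of 2-acyloxy-3-silyloxybuta-1,3-dienes and other 2-silyloxydienes with alkynyl ketones and propiolates, which gives cyclohexa-1,4-dienes that are then aromatised. One ring is closed, the six-membered carbocycle that becomes ring B, by intermolecular cycloaddition that forms C1'–C2' and C5'–C6' in the same step. No stereocentre is created, and the (S)-centre next to the carbonyl is remote from the reacting alkyne and is not enolised under neutral thermal conditions. The selectivity needed is regioselectivity, acyl carbon para to the silyloxy carbon and meta to the gallate-bearing carbon, and it is secured by the donor strength of the silyloxy oxygen over the cross-conjugated aroyloxy oxygen. The alkyne reacts only once because the adduct is a less reactive enone, and a radical inhibitor limits oligomerisation of the ynone.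

Step 13
Reactants: 19 5-{(S)-2-(benzyloxy)-3-[2-(benzyloxy)-4,6-bis(methoxymethoxy)phenyl]propanoyl}-2-(triisopropylsilyloxy)cyclohexa-1,4-dien-1-yl 3,4,5-tris(benzyloxy)benzoate
Product: 20 5-{(S)-2-(benzyloxy)-3-[2-(benzyloxy)-4,6-bis(methoxymethoxy)phenyl]propanoyl}-2-(triisopropylsilyloxy)phenyl 3,4,5-tris(benzyloxy)benzoate
Conditions: DDQ (1.1 equiv), toluene, 0 °C to rt
Reagents that add atoms: none
Why: Dehydrogenation of a cyclohexa-1,4-diene by a high-potential quinone (hydride abstraction from a doubly allylic CH2, then proton loss) gives the arene under neutral conditions; it is much faster than oxidation at the ring A benzylic carbon, so about one equivalent at low temperature suffices.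

Step 14
Reactants: 20 5-{(S)-2-(benzyloxy)-3-[2-(benzyloxy)-4,6-bis(methoxymethoxy)phenyl]propanoyl}-2-(triisopropylsilyloxy)phenyl 3,4,5-tris(benzyloxy)benzoate
Product: 21 5-{(1S,2S)-2-(benzyloxy)-3-[2-(benzyloxy)-4,6-bis(methoxymethoxy)phenyl]-1-hydroxypropyl}-2-(triisopropylsilyloxy)phenyl 3,4,5-tris(benzyloxy)benzoate
Conditions: KBH(s-Bu)3 (1.1 equiv), THF, −78 °C; AcOH quench at −78 °C
Reagents that add atoms: none
Why: Felkin–Anh reduction of an α-alkoxy ketone: with a bulky trialkylborohydride and a non-chelating potassium counter-ion, hydride adds anti to the C–OBn bond past the hydrogen on C3 and gives the syn (1S,2S) alcohol, so C3 sets C2; the hindered aryl ester is not attacked at −78 °C.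

Step 15
Reactants: 21 5-{(1S,2S)-2-(benzyloxy)-3-[2-(benzyloxy)-4,6-bis(methoxymethoxy)phenyl]-1-hydroxypropyl}-2-(triisopropylsilyloxy)phenyl 3,4,5-tris(benzyloxy)benzoate
Product: 22 5-{(1S,2S)-2-(benzyloxy)-3-[2-(benzyloxy)-4,6-dihydroxyphenyl]-1-hydroxypropyl}-2-(triisopropylsilyloxy)phenyl 3,4,5-tris(benzyloxy)benzoate
Conditions: HCl (1 M in MeOH), THF, rt
Reagents that add atoms: none
Why: Acid-catalysed acetal exchange removes both aryl methoxymethyl ethers as dimethoxymethane at room temperature; the aryl triisopropylsilyl ether, the benzyl ethers and the benzoate-type aryl ester react far more slowly, and the benzylic alcohol does not ionise because its ring carries a meta acyloxy group and the next carbon an alkoxy group.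

Step 16
Reactants: 22 5-{(1S,2S)-2-(benzyloxy)-3-[2-(benzyloxy)-4,6-dihydroxyphenyl]-1-hydroxypropyl}-2-(triisopropylsilyloxy)phenyl 3,4,5-tris(benzyloxy)benzoate
Product: 23 5-[(2R,3S)-3,5-bis(benzyloxy)-7-hydroxychroman-2-yl]-2-(triisopropylsilyloxy)phenyl 3,4,5-tris(benzyloxy)benzoate
Conditions: PPh3, DIAD, THF (0.01 M), 0 °C to rt
Reagents that add atoms: none
Why: Intramolecular Mitsunobu etherification, known for flavans and flavan-3-ols: the alkoxyphosphonium ion at C2 is displaced by the ortho phenoxide in a 6-exo-tet SN2 reaction with inversion, which turns (1S) into (2R) and gives the 2,3-trans flavan; the para phenol cannot reach C2, and dilution suppresses intermolecular alkylation.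

Step 17
Reactants: 23 5-[(2R,3S)-3,5-bis(benzyloxy)-7-hydroxychroman-2-yl]-2-(triisopropylsilyloxy)phenyl 3,4,5-tris(benzyloxy)benzoate, 15 3,4,5-tris(benzyloxy)benzoyl chloride
Product: 24 (2R,3S)-3,5-bis(benzyloxy)-2-{3-[3,4,5-tris(benzyloxy)benzoyloxy]-4-(triisopropylsilyloxy)phenyl}chroman-7-yl 3,4,5-tris(benzyloxy)benzoate
Conditions: Et3N, DMAP (cat.), CH2Cl2, 0 °C to rt
Reagents that add atoms: none
Why: Acylation of the only free hydroxyl (7-OH) with the acid chloride under nucleophilic catalysis; no phenol is free next to the 3'-ester, so no migration can occur.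

Step 18
Reactants: 24 (2R,3S)-3,5-bis(benzyloxy)-2-{3-[3,4,5-tris(benzyloxy)benzoyloxy]-4-(triisopropylsilyloxy)phenyl}chroman-7-yl 3,4,5-tris(benzyloxy)benzoate
Product: 25 (2R,3S)-3,5-bis(benzyloxy)-2-{4-hydroxy-3-[3,4,5-tris(benzyloxy)benzoyloxy]phenyl}chroman-7-yl 3,4,5-tris(benzyloxy)benzoate
Conditions: HF·pyridine, pyridine, THF, 0 °C to rt
Reagents that add atoms: none
Why: Fluoride cleavage of an aryl silyl ether in an acidic, buffered medium; no phenoxide is generated, which keeps the gallate on O3' from moving to the freed O4', and benzyl ethers and esters are inert.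

Step 19
Reactants: 25 (2R,3S)-3,5-bis(benzyloxy)-2-{4-hydroxy-3-[3,4,5-tris(benzyloxy)benzoyloxy]phenyl}chroman-7-yl 3,4,5-tris(benzyloxy)benzoate
Product: 26 catechin 7,3'-di-O-gallate, (2R,3S)-3,5-dihydroxy-2-[4-hydroxy-3-(3,4,5-trihydroxybenzoyloxy)phenyl]chroman-7-yl 3,4,5-trihydroxybenzoate
Conditions: H2 (1 atm), Pd(OH)2/C, THF–MeOH, rt
Reagents that add atoms: none
Why: Hydrogenolysis of eight benzyl ethers over Pd(OH)2 on carbon under neutral conditions; aryl esters and the benzylic C2–O1 bond of flavans survive such debenzylation, and the neutral medium avoids acyl migration and oxidation of the polyphenol.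

## Compound list

1 | 2,4,6-trihydroxybenzaldehyde | O=Cc1c(O)cc(O)cc1O | starting material
2 | 2-hydroxy-4,6-bis(methoxymethoxy)benzaldehyde | O=Cc1c(O)cc(OCOC)cc1OCOC | intermediate
3 | 2-(benzyloxy)-4,6-bis(methoxymethoxy)benzaldehyde | O=Cc1c(OCc2ccccc2)cc(OCOC)cc1OCOC | intermediate
4 | [2-(benzyloxy)-4,6-bis(methoxymethoxy)phenyl]methanol | OCc1c(OCc2ccccc2)cc(OCOC)cc1OCOC | intermediate
5 | 1-(benzyloxy)-2-(bromomethyl)-3,5-bis(methoxymethoxy)benzene | BrCc1c(OCc2ccccc2)cc(OCOC)cc1OCOC | intermediate
6 | (R)-4-benzyloxazolidin-2-one | O=C1N[C@H](Cc2ccccc2)CO1 | starting material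
7 | benzyloxyacetyl chloride | O=C(Cl)COCc1ccccc1 | starting material
8 | lithium (R)-4-benzyl-2-oxooxazolidin-3-ide | [Li]N1C(=O)OC[C@H]1Cc1ccccc1 | intermediate (not isolated)
9 | (R)-4-benzyl-3-[2-(benzyloxy)acetyl]oxazolidin-2-one | O=C(COCc1ccccc1)N1C(=O)OC[C@H]1Cc1ccccc1 | intermediate
10 | sodium (Z)-1-[(R)-4-benzyl-2-oxooxazolidin-3-yl]-2-(benzyloxy)ethen-1-olate | [Na]O/C(=C\OCc1ccccc1)N1C(=O)OC[C@H]1Cc1ccccc1 | intermediate (not isolated)
11 | (R)-4-benzyl-3-{(S)-2-(benzyloxy)-3-[2-(benzyloxy)-4,6-bis(methoxymethoxy)phenyl]propanoyl}oxazolidin-2-one | O=C([C@@H](OCc1ccccc1)Cc1c(OCOC)cc(OCOC)cc1OCc1ccccc1)N1C(=O)OC[C@H]1Cc1ccccc1 | intermediate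
12 | (S)-2-(benzyloxy)-3-[2-(benzyloxy)-4,6-bis(methoxymethoxy)phenyl]-N-methoxy-N-methylpropanamide | CON(C)C(=O)[C@@H](OCc1ccccc1)Cc1c(OCOC)cc(OCOC)cc1OCc1ccccc1 | intermediate
13 | (S)-4-(benzyloxy)-5-[2-(benzyloxy)-4,6-bis(methoxymethoxy)phenyl]pent-1-yn-3-one | C#CC(=O)[C@@H](OCc1ccccc1)Cc1c(OCOC)cc(OCOC)cc1OCc1ccccc1 | intermediate
14 | 3,4,5-tris(benzyloxy)benzoic acid | OC(=O)c1cc(OCc2ccccc2)c(OCc2ccccc2)c(OCc2ccccc2)c1 | starting material
15 | 3,4,5-tris(benzyloxy)benzoyl chloride | ClC(=O)c1cc(OCc2ccccc2)c(OCc2ccccc2)c(OCc2ccccc2)c1 | intermediate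
16 | biacetyl (butane-2,3-dione) | CC(=O)C(C)=O | starting material
17 | 3-oxobut-1-en-2-yl 3,4,5-tris(benzyloxy)benzoate | CC(=O)C(=C)OC(=O)c1cc(OCc2ccccc2)c(OCc2ccccc2)c(OCc2ccccc2)c1 | intermediate
18 | 3-(triisopropylsilyloxy)buta-1,3-dien-2-yl 3,4,5-tris(benzyloxy)benzoate | C=C(O[Si](C(C)C)(C(C)C)C(C)C)C(=C)OC(=O)c1cc(OCc2ccccc2)c(OCc2ccccc2)c(OCc2ccccc2)c1 | intermediate
19 | 5-{(S)-2-(benzyloxy)-3-[2-(benzyloxy)-4,6-bis(methoxymethoxy)phenyl]propanoyl}-2-(triisopropylsilyloxy)cyclohexa-1,4-dien-1-yl 3,4,5-tris(benzyloxy)benzoate | O=C(C1=CCC(O[Si](C(C)C)(C(C)C)C(C)C)=C(OC(=O)c2cc(OCc3ccccc3)c(OCc3ccccc3)c(OCc3ccccc3)c2)C1)[C@@H](OCc1ccccc1)Cc1c(OCOC)cc(OCOC)cc1OCc1ccccc1 | intermediate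
20 | 5-{(S)-2-(benzyloxy)-3-[2-(benzyloxy)-4,6-bis(methoxymethoxy)phenyl]propanoyl}-2-(triisopropylsilyloxy)phenyl 3,4,5-tris(benzyloxy)benzoate | O=C(c1ccc(O[Si](C(C)C)(C(C)C)C(C)C)c(OC(=O)c2cc(OCc3ccccc3)c(OCc3ccccc3)c(OCc3ccccc3)c2)c1)[C@@H](OCc1ccccc1)Cc1c(OCOC)cc(OCOC)cc1OCc1ccccc1 | intermediate
21 | 5-{(1S,2S)-2-(benzyloxy)-3-[2-(benzyloxy)-4,6-bis(methoxymethoxy)phenyl]-1-hydroxypropyl}-2-(triisopropylsilyloxy)phenyl 3,4,5-tris(benzyloxy)benzoate | O[C@@H](c1ccc(O[Si](C(C)C)(C(C)C)C(C)C)c(OC(=O)c2cc(OCc3ccccc3)c(OCc3ccccc3)c(OCc3ccccc3)c2)c1)[C@@H](OCc1ccccc1)Cc1c(OCOC)cc(OCOC)cc1OCc1ccccc1 | intermediate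
22 | 5-{(1S,2S)-2-(benzyloxy)-3-[2-(benzyloxy)-4,6-dihydroxyphenyl]-1-hydroxypropyl}-2-(triisopropylsilyloxy)phenyl 3,4,5-tris(benzyloxy)benzoate | O[C@@H](c1ccc(O[Si](C(C)C)(C(C)C)C(C)C)c(OC(=O)c2cc(OCc3ccccc3)c(OCc3ccccc3)c(OCc3ccccc3)c2)c1)[C@@H](OCc1ccccc1)Cc1c(O)cc(O)cc1OCc1ccccc1 | intermediate
23 | 5-[(2R,3S)-3,5-bis(benzyloxy)-7-hydroxychroman-2-yl]-2-(triisopropylsilyloxy)phenyl 3,4,5-tris(benzyloxy)benzoate | Oc1cc(OCc2ccccc2)c2c(c1)O[C@H](c1ccc(O[Si](C(C)C)(C(C)C)C(C)C)c(OC(=O)c3cc(OCc4ccccc4)c(OCc4ccccc4)c(OCc4ccccc4)c3)c1)[C@@H](OCc1ccccc1)C2 | intermediate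
24 | (2R,3S)-3,5-bis(benzyloxy)-2-{3-[3,4,5-tris(benzyloxy)benzoyloxy]-4-(triisopropylsilyloxy)phenyl}chroman-7-yl 3,4,5-tris(benzyloxy)benzoate | O=C(Oc1cc(OCc2ccccc2)c2c(c1)O[C@H](c1ccc(O[Si](C(C)C)(C(C)C)C(C)C)c(OC(=O)c3cc(OCc4ccccc4)c(OCc4ccccc4)c(OCc4ccccc4)c3)c1)[C@@H](OCc1ccccc1)C2)c1cc(OCc2ccccc2)c(OCc2ccccc2)c(OCc2ccccc2)c1 | intermediate
25 | (2R,3S)-3,5-bis(benzyloxy)-2-{4-hydroxy-3-[3,4,5-tris(benzyloxy)benzoyloxy]phenyl}chroman-7-yl 3,4,5-tris(benzyloxy)benzoate | O=C(Oc1cc(OCc2ccccc2)c2c(c1)O[C@H](c1ccc(O)c(OC(=O)c3cc(OCc4ccccc4)c(OCc4ccccc4)c(OCc4ccccc4)c3)c1)[C@@H](OCc1ccccc1)C2)c1cc(OCc2ccccc2)c(OCc2ccccc2)c(OCc2ccccc2)c1 | intermediate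
26 | catechin 7,3'-di-O-gallate, (2R,3S)-3,5-dihydroxy-2-[4-hydroxy-3-(3,4,5-trihydroxybenzoyloxy)phenyl]chroman-7-yl 3,4,5-trihydroxybenzoate | O=C(Oc1cc(O)c2c(c1)O[C@H](c1ccc(O)c(OC(=O)c3cc(O)c(O)c(O)c3)c1)[C@@H](O)C2)c1cc(O)c(O)c(O)c1 | target

## Step count and least certain steps

Total: 19 steps. Longest linear sequence: 15 steps (steps 1–4, 6–8 and 12–19).

**Step 12 (key step).** The regioselectivity may be eroded because the aroyloxy oxygen competes with the silyloxy group in polarising the diene. The cycloaddition of the hindered 2,3-disubstituted diene may also be slow enough for the ynone to oligomerise. Fallback: the bias is replaced by symmetry. Ynone 13 is heated with commercial 2,3-bis(trimethylsilyloxy)buta-1,3-diene to give (S)-2-(benzyloxy)-3-[2-(benzyloxy)-4,6-bis(methoxymethoxy)phenyl]-1-[4,5-bis(trimethylsilyloxy)cyclohexa-1,4-dien-1-yl]propan-1-one F1, in which no regiochemical question arises. DDQ gives the bis(trimethylsilyl) aryl ketone (S)-2-(benzyloxy)-3-[2-(benzyloxy)-4,6-bis(methoxymethoxy)phenyl]-1-[3,4-bis(trimethylsilyloxy)phenyl]propan-1-one F2, and aqueous citric acid in THF gives the catechol ketone (S)-2-(benzyloxy)-3-[2-(benzyloxy)-4,6-bis(methoxymethoxy)phenyl]-1-(3,4-dihydroxyphenyl)propan-1-one F3. The more acidic 4'-hydroxyl, para to the ketone, is silylated with TIPSCl and imidazole to give (S)-2-(benzyloxy)-3-[2-(benzyloxy)-4,6-bis(methoxymethoxy)phenyl]-1-[3-hydroxy-4-(triisopropylsilyloxy)phenyl]propan-1-one F4. Acylation with 15 (Et3N, DMAP) returns to the route at 20.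

**Step 6.** The trialkoxybenzyl bromide may be lost by ionisation and self-alkylation before the enolate captures it. Fallback: the C3–C4 bond is made from aldehyde 3 by an aldol reaction. (S)-4-Benzyloxazolidin-2-one is acylated with 7 as in step 5 to give (S)-4-benzyl-3-[2-(benzyloxy)acetyl]oxazolidin-2-one F5. Its boron enolate (Bu2BOTf, Et3N) adds to 3 in an Evans syn-aldol reaction, which attacks the enolate face opposite to that of the alkylation and so gives the same C3 configuration, to furnish (S)-4-benzyl-3-{(2S,3R)-2-(benzyloxy)-3-[2-(benzyloxy)-4,6-bis(methoxymethoxy)phenyl]-3-hydroxypropanoyl}oxazolidin-2-one F6. Thiocarbonyldiimidazole gives (S)-4-benzyl-3-{(2S,3R)-2-(benzyloxy)-3-[2-(benzyloxy)-4,6-bis(methoxymethoxy)phenyl]-3-[(1H-imidazol-1-ylcarbonothioyl)oxy]propanoyl}oxazolidin-2-one F7. Barton–McCombie deoxygenation (Bu3SnH, AIBN) gives (S)-4-benzyl-3-{(S)-2-(benzyloxy)-3-[2-(benzyloxy)-4,6-bis(methoxymethoxy)phenyl]propanoyl}oxazolidin-2-one F8, and the conditions of step 7 return to the route at 12.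

**Step 14.** Facial selectivity may be poor if a chelated transition state competes, and hydride may attack the aryl ester. Fallback: the reduction is put under catalyst control. Ketone 20 is reduced with BH3·SMe2 and (S)-2-methyl-CBS-oxazaborolidine, which treats the aryl group as the large substituent and should deliver the same (1S)-alcohol 21 while leaving esters alone.

**Step 15.** The aryl gallate may undergo methanolysis, or the freed ring A may be alkylated at carbon by the methoxymethyl cation. Fallback: the acetals are removed without Brønsted acid or alcohol. TMSOTf and 2,2'-bipyridyl in CH2Cl2 convert the aryl methoxymethyl ethers of 21 into silyl ethers and silylate the alcohol, giving 5-{(1S,2S)-2-(benzyloxy)-3-[2-(benzyloxy)-4,6-bis(trimethylsilyloxy)phenyl]-1-(trimethylsilyloxy)propyl}-2-(triisopropylsilyloxy)phenyl 3,4,5-tris(benzyloxy)benzoate F9. Water in THF hydrolyses it and returns to the route at 22.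

**Step 16.** Stereospecificity may be lost through partial ionisation at C2, and elimination towards the enol ether may compete. Fallback: the closure is run as a cation cyclisation. Diol 22 is treated with BF3·OEt2 in CH2Cl2 at low temperature, so that the ortho phenol captures the benzylic cation through the chair-like arrangement with both substituents equatorial, which favours the same trans flavan 23.

**Step 18.** The galloyl group may migrate from O3' to O4' once the neighbouring phenol is free. Fallback: the order of unmasking is reversed so that the free catechol monoester appears only in the last operation. Compound 24 is hydrogenolysed first (H2, Pd(OH)2/C) to (2R,3S)-3,5-dihydroxy-2-[3-(3,4,5-trihydroxybenzoyloxy)-4-(triisopropylsilyloxy)phenyl]chroman-7-yl 3,4,5-trihydroxybenzoate F10, and HF·pyridine then gives 26 directly.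

## Further compounds

F1 | step 12 | (S)-2-(benzyloxy)-3-[2-(benzyloxy)-4,6-bis(methoxymethoxy)phenyl]-1-[4,5-bis(trimethylsilyloxy)cyclohexa-1,4-dien-1-yl]propan-1-one | O=C(C1=CCC(O[Si](C)(C)C)=C(O[Si](C)(C)C)C1)[C@@H](OCc1ccccc1)Cc1c(OCOC)cc(OCOC)cc1OCc1ccccc1
F2 | step 12 | (S)-2-(benzyloxy)-3-[2-(benzyloxy)-4,6-bis(methoxymethoxy)phenyl]-1-[3,4-bis(trimethylsilyloxy)phenyl]propan-1-one | O=C(c1ccc(O[Si](C)(C)C)c(O[Si](C)(C)C)c1)[C@@H](OCc1ccccc1)Cc1c(OCOC)cc(OCOC)cc1OCc1ccccc1
F3 | step 12 | (S)-2-(benzyloxy)-3-[2-(benzyloxy)-4,6-bis(methoxymethoxy)phenyl]-1-(3,4-dihydroxyphenyl)propan-1-one | O=C(c1ccc(O)c(O)c1)[C@@H](OCc1ccccc1)Cc1c(OCOC)cc(OCOC)cc1OCc1ccccc1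
F4 | step 12 | (S)-2-(benzyloxy)-3-[2-(benzyloxy)-4,6-bis(methoxymethoxy)phenyl]-1-[3-hydroxy-4-(triisopropylsilyloxy)phenyl]propan-1-one | O=C(c1ccc(O[Si](C(C)C)(C(C)C)C(C)C)c(O)c1)[C@@H](OCc1ccccc1)Cc1c(OCOC)cc(OCOC)cc1OCc1ccccc1
F5 | step 6 | (S)-4-benzyl-3-[2-(benzyloxy)acetyl]oxazolidin-2-one | O=C(COCc1ccccc1)N1C(=O)OC[C@@H]1Cc1ccccc1
F6 | step 6 | (S)-4-benzyl-3-{(2S,3R)-2-(benzyloxy)-3-[2-(benzyloxy)-4,6-bis(methoxymethoxy)phenyl]-3-hydroxypropanoyl}oxazolidin-2-one | O=C([C@@H](OCc1ccccc1)[C@H](O)c1c(OCOC)cc(OCOC)cc1OCc1ccccc1)N1C(=O)OC[C@@H]1Cc1ccccc1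
F7 | step 6 | (S)-4-benzyl-3-{(2S,3R)-2-(benzyloxy)-3-[2-(benzyloxy)-4,6-bis(methoxymethoxy)phenyl]-3-[(1H-imidazol-1-ylcarbonothioyl)oxy]propanoyl}oxazolidin-2-one | O=C([C@@H](OCc1ccccc1)[C@H](OC(=S)n1ccnc1)c1c(OCOC)cc(OCOC)cc1OCc1ccccc1)N1C(=O)OC[C@@H]1Cc1ccccc1
F8 | step 6 | (S)-4-benzyl-3-{(S)-2-(benzyloxy)-3-[2-(benzyloxy)-4,6-bis(methoxymethoxy)phenyl]propanoyl}oxazolidin-2-one | O=C([C@@H](OCc1ccccc1)Cc1c(OCOC)cc(OCOC)cc1OCc1ccccc1)N1C(=O)OC[C@@H]1Cc1ccccc1
F0 | step 14 | none | none
F9 | step 15 | 5-{(1S,2S)-2-(benzyloxy)-3-[2-(benzyloxy)-4,6-bis(trimethylsilyloxy)phenyl]-1-(trimethylsilyloxy)propyl}-2-(triisopropylsilyloxy)phenyl 3,4,5-tris(benzyloxy)benzoate | C[Si](C)(C)O[C@@H](c1ccc(O[Si](C(C)C)(C(C)C)C(C)C)c(OC(=O)c2cc(OCc3ccccc3)c(OCc3ccccc3)c(OCc3ccccc3)c2)c1)[C@@H](OCc1ccccc1)Cc1c(O[Si](C)(C)C)cc(O[Si](C)(C)C)cc1OCc1ccccc1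
F0 | step 16 | none | none
F10 | step 18 | (2R,3S)-3,5-dihydroxy-2-[3-(3,4,5-trihydroxybenzoyloxy)-4-(triisopropylsilyloxy)phenyl]chroman-7-yl 3,4,5-trihydroxybenzoate | O=C(Oc1cc(O)c2c(c1)O[C@H](c1ccc(O[Si](C(C)C)(C(C)C)C(C)C)c(OC(=O)c3cc(O)c(O)c(O)c3)c1)[C@@H](O)C2)c1cc(O)c(O)c(O)c1
A1 | alternative 1 | 5,4'-di-O-benzyl-(+)-catechin, (2R,3S) | Oc1cc(OCc2ccccc2)c2c(c1)O[C@H](c1ccc(OCc3ccccc3)c(O)c1)[C@@H](O)C2
A2 | alternative 1 | (2S)-1-[4-(benzyloxy)-3-(methoxymethoxy)phenyl]-3-[2-(benzyloxy)-4,6-bis(methoxymethoxy)phenyl]propane-1,2-diol, both C1 epimers | OC(c1ccc(OCc2ccccc2)c(OCOC)c1)[C@@H](O)Cc1c(OCOC)cc(OCOC)cc1OCc1ccccc1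
A3 | alternative 2 | (2R,3S)-5-(benzyloxy)-2-[4-(benzyloxy)-3-{[3,4,5-tris(benzyloxy)benzoyl]oxy}phenyl]-3-{[(benzyloxy)carbonyl]oxy}chroman-7-yl 3,4,5-tris(benzyloxy)benzoate | O=C(Oc1cc(OCc2ccccc2)c2c(c1)O[C@H](c1ccc(OCc3ccccc3)c(OC(=O)c3cc(OCc4ccccc4)c(OCc4ccccc4)c(OCc4ccccc4)c3)c1)[C@@H](OC(=O)OCc1ccccc1)C2)c1cc(OCc2ccccc2)c(OCc2ccccc2)c(OCc2ccccc2)c1
A4 | alternative 2 | 3-(benzyloxy)-5-hydroxy-4-(hydroxymethyl)phenyl 3,4,5-tris(benzyloxy)benzoate | OCc1c(O)cc(OC(=O)c2cc(OCc3ccccc3)c(OCc3ccccc3)c(OCc3ccccc3)c2)cc1OCc1ccccc1
A5 | alternative 2 | 2-(benzyloxy)-5-[(E)-2-{[(benzyloxy)carbonyl]oxy}ethenyl]phenyl 3,4,5-tris(benzyloxy)benzoate | O=C(OCc1ccccc1)O/C=C/c1ccc(OCc2ccccc2)c(OC(=O)c2cc(OCc3ccccc3)c(OCc3ccccc3)c(OCc3ccccc3)c2)c1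
A6 | alternative 3 | (2R,3S)-2-[4-(benzyloxy)-3-(triisopropylsilyloxy)phenyl]-3-hydroxy-7-(triisopropylsilyloxy)-2,3,4,6,7,8-hexahydro-5H-chromen-5-one, both C7 epimers | O=C1CC(O[Si](C(C)C)(C(C)C)C(C)C)CC2=C1C[C@H](O)[C@@H](c1ccc(OCc3ccccc3)c(O[Si](C(C)C)(C(C)C)C(C)C)c1)O2
A7 | alternative 3 | 5-(triisopropylsilyloxy)cyclohexane-1,3-dione | O=C1CC(O[Si](C(C)C)(C(C)C)C(C)C)CC(=O)C1
A8 | alternative 3 | (2R,3S)-3-[4-(benzyloxy)-3-(triisopropylsilyloxy)phenyl]oxirane-2-carbaldehyde | O=C[C@@H]1O[C@H]1c1ccc(OCc2ccccc2)c(O[Si](C(C)C)(C(C)C)C(C)C)c1
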